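Do not read 4.3 s, the half-life of target under the over-reaction step at the charged reagent in Sunday's, as the time scale of the over-reaction product, since target has to be made first.

    substrate → intermediate (k1 = 0.11 /s, Ea1 = 81.0 kJ/mol)
    reagent ⇌ dormant form (K2 = 0.58, k2 = 0.48 /s, Ea2 = 63.0 kJ/mol, ΔH2 = −24.0 kJ/mol)
    reagent + target → over-reaction product (k3 = 89 /M/s, Ea3 = 39.0 kJ/mol)
    reagent + intermediate ⇌ target (K4 = 3000 /M, k4 = 54 /M/s, Ea4 = 45.0 kJ/mol, ΔH4 = 22.0 kJ/mol)
    (constants at 25 °C)

| flask | substrate | reagent | temperature | time | remark |
|---|---|---|---|---|---|
| Wednesday's | 1.0 mM | 1.80 mM (fed, over 20 s) | 25 °C | 25 s | all else is in the flask from the start; the feed brings no volume worth counting |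
| Monday's | 1.0 mM (fed, over 20 s) | 1.80 mM |  | 25 s | the addition at −5 °C, then warmed to 25 °C; the feed brings no volume worth counting |
| Sunday's | 1.0 mM | 1.80 mM | 25 °C | 25 s | everything together at the start |
| Saturday's | 1.0 mM (fed, over 20 s) | 1.80 mM | 25 °C | 25 s | all else is in the flask from the start; the feed brings no volume worth counting |

- the flask with the highest amount of over-reaction product, in percent of the substrate charged ("all alike" if they lie within 1.5 percentage points) (Wednesday's / Monday's / Sunday's / Saturday's / all alike)
- final over-reaction product, as a percentage of the substrate charged, in Wednesday's
- final over-reaction product, as a percentage of the substrate charged, in Monday's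
- final over-reaction product, as a percentage of the substrate charged, in Sunday's
- final over-reaction product, as a percentage of the substrate charged, in Saturday's

- the constants hold at 25 °C; other temperatures follow from the activation energies and enthalpies

Treat the chain as 3 first-order lags in series: substrate to intermediate, intermediate to target, target to over-reaction product. In Sunday's, reagent and dormant form relax with a half-life of 0.530 s, much shorter than the 6.3 s of substrate, so hold free [reagent] at 1.14 mM. That makes both reagent steps pseudo-first-order. As a first pass, neglect the way back from target, since the equilibrium constant times held [reagent] is 3.42. Add the 3 lifetimes: 35.2 s is the transit time, the mean passage through the chain. Divide the available clock by it to get the count n. With x = 3n, equal lags pass a share 1 − exp(−x)·(1 + x + x·x/2).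

Now turn the settings. Charge both together, as in Sunday's: n = 0.710, and the share is 35.9%. Read that as high, because passage of the whole charge would draw 2.00 mM of reagent against 1.80 mM charged, so a held [reagent] overstates the later part of the run. Feed the substrate, as in Saturday's: it enters 10.0 s late on average, so n = 0.426 and the share is 13.8%. Feed the reagent, as in Wednesday's: substrate keeps the full clock, but mean [reagent] falls to 60.0% of the held value. Stretching both reagent lifetimes accordingly gives n = 0.475 and a share of 17.3%. Chill the feed, as in Monday's: take the cold stretch as a stopped clock, because substrate's step has the steepest activation energy. Then n = 0.142 and the share is 0.939%. My ranking puts Sunday's highest.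

The forecast named Sunday's and gave 17.5% for Wednesday's, 1.2% for Monday's, 25% for Sunday's and 13% for Saturday's, lower than my Sunday's figure, holding that “whichever flask gets target and free reagent together earliest makes the most”.

The simulation puts Sunday's highest, with 17.6% in Wednesday's, 1.14% in Monday's, 25.1% in Sunday's and 12.6% in Saturday's.

Sunday's parts from my count by 11 percentage points: at 25.0 s its reagent stands at 37.7% of charge, against the held share of 63.3%. Apply the same count to the neighbour, Sunday's read at 6.0 s. With the transit time unchanged, n = 0.170 and the share comes to 1.52%. That reading shows 1.60% of over-reaction product, with reagent at 59.4% of its charge.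

The rate constants are assumed; no experiment stands behind them.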